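**Plan**
- Late adjustments: the 4'-O-MOM group and the CHO/CO2Me oxidation level are handled last. The C5–prenyl bond is cut by a retro-Claisen shift back to a 4-O-(1,1-dimethylallyl) ether.
- Core disconnection: O1–C2 and C2–C1' are cut together. C2 holds both O1 and ring B, so it can enter as the CBr2 terminus of a dibromoacrylate whose α-carbon is C3 and whose ester carbon is the later CHO.
- Enabling feature: C3a sits between the oxygen-bearing carbons C4 and C7a. Ring A can therefore be a 2-substituted 5-methoxyresorcinol with two equivalent phenols; one becomes O1 and the other stays as the C4 hydroxyl.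
- Forward order: ring A is bought. C3a–C3 (lithiation, oxalate) and C3=C2 (dibromoolefination) are added. The furan ring closes and ring B (a boronic acid) is joined in one flask. The prenyl group, the aldehyde and the free 4'-phenol follow.
- Stereochemistry: the target has no stereocentre and no E/Z alkene, so none has to be set.

Key step: step 7

Assumption: lithiation of the bis-MOM ether is taken to occur at the carbon flanked by both OCH2OCH3 groups, the stronger pair of directing groups. Benzofuran numbering is used throughout, with ring A the benzo ring and ring B the 2-aryl ring (primed positions).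

Step 1
Reactants: 1 5-methoxyresorcinol
Product: 2 1-methoxy-3,5-bis(methoxymethoxy)benzene
Conditions: MOMCl (2.5 equiv), iPr2NEt, CH2Cl2, 0 °C → rt
Reagents that add atoms: chloromethyl methyl ether (MOMCl), COCCl
Why: O-alkylation of both phenols with the reactive α-chloro ether (MOM protection) installs the two groups that direct the next lithiation and later leave under mild acid.

Step 2
Reactants: 2 1-methoxy-3,5-bis(methoxymethoxy)benzene; 3 dimethyl oxalate
Product: 5 methyl 2-[4-methoxy-2,6-bis(methoxymethoxy)phenyl]-2-oxoacetate, via aryllithium 4 (not isolated)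
Conditions: n-BuLi, THF, 0 °C → rt; cannulated into 3 (3 equiv), THF, −78 °C; AcOH quench at −78 °C
Reagents that add atoms: dimethyl oxalate 3, COC(=O)C(=O)OC
Why: Directed ortho-metalation should take place at the one carbon flanked by two chelating OMOM groups, and inverse addition of 4 to excess oxalate stops the acyl substitution at the α-keto ester because the tetrahedral adduct persists until the cold acid quench.

Step 3
Reactants: 5 methyl 2-[4-methoxy-2,6-bis(methoxymethoxy)phenyl]-2-oxoacetate; 6 carbon tetrabromide
Product: 7 methyl 3,3-dibromo-2-[4-methoxy-2,6-bis(methoxymethoxy)phenyl]acrylate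
Conditions: 6 (2 equiv), PPh3 (4 equiv), CH2Cl2, 0 °C; then Et3N (1 equiv), 5, 0 °C → rt
Reagents that add atoms: carbon tetrabromide 6, BrC(Br)(Br)Br
Why: The Ramirez dibromoolefination (first stage of the Corey–Fuchs sequence), a Wittig reaction known for aryl glyoxylates, should engage only the ketone carbonyl, which the neighbouring ester activates strongly, while preforming the ylide and adding Et3N keep free phosphine and acid away from the dicarbonyl and the MOM ethers.

Step 4
Reactants: 7 methyl 3,3-dibromo-2-[4-methoxy-2,6-bis(methoxymethoxy)phenyl]acrylate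
Product: 8 methyl 3,3-dibromo-2-(2,6-dihydroxy-4-methoxyphenyl)acrylate
Conditions: conc. HCl (cat.), MeOH, 40 °C
Reagents that add atoms: none
Why: Acid-catalysed transacetalisation to methanol removes both aryl MOM ethers, and methanol as solvent matches the methyl ester and keeps the hydroxy ester open, since any lactone formed onto the ester is re-opened by methanolysis.

Step 5
Reactants: 9 4-bromo-3-methoxyphenol
Product: 10 1-bromo-2-methoxy-4-(methoxymethoxy)benzene
Conditions: MOMCl, iPr2NEt, CH2Cl2, 0 °C → rt
Reagents that add atoms: chloromethyl methyl ether (MOMCl), COCCl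
Why: MOM protection of the phenol gives an acetal that should withstand n-BuLi, aqueous base, heat, LiAlH4 and MnO2 in the steps that follow.

Step 6
Reactants: 10 1-bromo-2-methoxy-4-(methoxymethoxy)benzene
Product: 13 [2-methoxy-4-(methoxymethoxy)phenyl]boronic acid, via aryllithium 11 (not isolated), via lithium triisopropoxyborate 12 (not isolated)
Conditions: n-BuLi, THF, −78 °C; B(OiPr)3, −78 °C → rt; 1 M HCl to pH 6, 0 °C
Reagents that add atoms: triisopropyl borate, CC(C)OB(OC(C)C)OC(C)C; water, O
Why: Bromine–lithium exchange, trapping of the aryllithium with the borate and cold, barely acidic hydrolysis (lithiation–borylation) is the standard route to aryl boronic acids and leaves the MOM ether intact.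

Step 7
Reactants: 8 methyl 3,3-dibromo-2-(2,6-dihydroxy-4-methoxyphenyl)acrylate; 13 [2-methoxy-4-(methoxymethoxy)phenyl]boronic acid
Product: 15 methyl 4-hydroxy-6-methoxy-2-[2-methoxy-4-(methoxymethoxy)phenyl]benzofuran-3-carboxylate, via 2-bromobenzofuran 14 (not isolated)
Conditions: K3PO4 (4 equiv), CuI (5 mol%), 1,4-dioxane, 80 °C, Ar; then 13 (1.3 equiv), Pd(PPh3)4 (5 mol%), H2O (dioxane–H2O 10:1), 90 °C, same flask
Reagents that add atoms: none
Why: K3PO4 generates the phenoxide of 8, which adds to the CBr2 carbon (the β-carbon of the acrylate), and the ester enolate expels bromide, an addition–elimination that forms O1–C2 and closes the furan ring in a 5-endo-trig mode at oxygen to give 14; CuI is added because Ullmann-type vinylic C–O coupling is the established way from 2-(gem-dibromovinyl)phenols to 2-bromobenzofurans and supplies an in-plane pathway if the 5-endo attack is slow. Zerovalent palladium then inserts into the C2–Br bond of 14, which O1 and the C3 ester activate, and transmetalation from the boronate of 13 followed by reductive elimination forms C2–C1' (Suzuki–Miyaura coupling). The closest known reaction type is the tandem intramolecular C–O bond formation and Suzuki coupling of 2-(gem-dibromovinyl)phenols to 2-arylbenzofurans, applied here to an olefin that also carries an ester. No stereocentre is created and no regiocontrol between the phenols is needed, because the mirror symmetry of ring A makes them equivalent and the one left over is the C4 hydroxyl. Attack at CBr2 rather than at the ester carbonyl is secured because lactonisation is reversible and would press a bromine against the C4 oxygen in the planar lactone, whereas bromide loss is irreversible and aromatises the furan. Entry of only one aryl group is secured by adding 13 and Pd(PPh3)4 only after 8 has been consumed, so that palladium meets a single C–Br bond.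

Step 8
Reactants: 16 2-methylbut-3-en-2-ol
Product: 18 tert-butyl (2-methylbut-3-en-2-yl) carbonate, via lithium alkoxide 17 (not isolated)
Conditions: n-BuLi, THF, 0 °C; Boc2O, 0 °C → rt; H2O
Reagents that add atoms: di-tert-butyl dicarbonate (Boc2O), CC(C)(C)OC(=O)OC(=O)OC(C)(C)C
Why: Acylation of the preformed tertiary alkoxide with Boc2O is the usual preparation of mixed tert-alkyl allylic carbonates and avoids acid that would ionise the tertiary allylic alcohol.

Step 9
Reactants: 15 methyl 4-hydroxy-6-methoxy-2-[2-methoxy-4-(methoxymethoxy)phenyl]benzofuran-3-carboxylate; 18 tert-butyl (2-methylbut-3-en-2-yl) carbonate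
Product: 19 methyl 6-methoxy-2-[2-methoxy-4-(methoxymethoxy)phenyl]-4-[(2-methylbut-3-en-2-yl)oxy]benzofuran-3-carboxylate
Conditions: 18 (2 equiv), Pd(PPh3)4 (5 mol%), THF, 0–5 °C
Reagents that add atoms: none
Why: In this Tsuji–Trost O-allylation zerovalent palladium ionises 18 with loss of CO2, the tert-butoxide set free deprotonates the only free phenol, and at low temperature the phenoxide attacks the more substituted terminus of the 1,1-dimethyl-π-allyl complex, the known kinetic route to aryl 1,1-dimethylallyl ethers.

Step 10
Reactants: 19 methyl 6-methoxy-2-[2-methoxy-4-(methoxymethoxy)phenyl]-4-[(2-methylbut-3-en-2-yl)oxy]benzofuran-3-carboxylate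
Product: 21 methyl 4-hydroxy-6-methoxy-2-[2-methoxy-4-(methoxymethoxy)phenyl]-5-(3-methylbut-2-en-1-yl)benzofuran-3-carboxylate, via C5 dienone 20 (not isolated)
Conditions: toluene, 110 °C, sealed tube
Reagents that add atoms: none
Why: The aromatic Claisen rearrangement can only reach C5 because the other ortho position is the ring-fusion carbon C3a, the allyl inversion of the [3,3] shift turns the 1,1-dimethylallyl unit into a prenyl group, and dienone 20 tautomerises to the phenol.

Step 11
Reactants: 21 methyl 4-hydroxy-6-methoxy-2-[2-methoxy-4-(methoxymethoxy)phenyl]-5-(3-methylbut-2-en-1-yl)benzofuran-3-carboxylate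
Product: 22 3-(hydroxymethyl)-6-methoxy-2-[2-methoxy-4-(methoxymethoxy)phenyl]-5-(3-methylbut-2-en-1-yl)benzofuran-4-ol
Conditions: LiAlH4 (3 equiv), THF, 0 °C → rt; H2O, 15% aq NaOH, H2O; crude product used directly
Reagents that add atoms: none
Why: Hydride reduction of the ester with LiAlH4 should give the primary alcohol while the phenol is only deprotonated and the MOM ether, aryl ethers and isolated alkene are inert, and the basic work-up avoids ionisation of the electron-rich carbinol.

Step 12
Reactants: 22 3-(hydroxymethyl)-6-methoxy-2-[2-methoxy-4-(methoxymethoxy)phenyl]-5-(3-methylbut-2-en-1-yl)benzofuran-4-ol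
Product: 23 4-hydroxy-6-methoxy-2-[2-methoxy-4-(methoxymethoxy)phenyl]-5-(3-methylbut-2-en-1-yl)benzofuran-3-carbaldehyde
Conditions: activated MnO2 (15 equiv), CH2Cl2, rt
Reagents that add atoms: none
Why: MnO2 oxidation is selective for benzylic and heteroaryl carbinols, stops at the aldehyde and is routinely used on hydroxybenzyl alcohols without harm to the phenol or the prenyl group.

Step 13
Reactants: 23 4-hydroxy-6-methoxy-2-[2-methoxy-4-(methoxymethoxy)phenyl]-5-(3-methylbut-2-en-1-yl)benzofuran-3-carbaldehyde
Product: 24 ebenfuran IV, 4-hydroxy-2-(4-hydroxy-2-methoxyphenyl)-6-methoxy-5-(3-methylbut-2-en-1-yl)benzofuran-3-carbaldehyde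
Conditions: conc. HCl (cat.), MeOH, rt → 40 °C
Reagents that add atoms: none
Why: Acid-catalysed MOM cleavage (transacetalisation to methanol) is well precedented beside ortho-prenyl phenols, because chroman formation needs stronger acid and here the C4 hydroxyl is further tied up in a hydrogen bond to the C3 aldehyde.

**Compound list**
1 | 5-methoxyresorcinol | COc1cc(O)cc(O)c1 | starting material
2 | 1-methoxy-3,5-bis(methoxymethoxy)benzene | COCOc1cc(OC)cc(OCOC)c1 | intermediate
3 | dimethyl oxalate | COC(=O)C(=O)OC | starting material
4 | [4-methoxy-2,6-bis(methoxymethoxy)phenyl]lithium | [Li]c1c(OCOC)cc(OC)cc1OCOC | intermediate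
5 | methyl 2-[4-methoxy-2,6-bis(methoxymethoxy)phenyl]-2-oxoacetate | COC(=O)C(=O)c1c(OCOC)cc(OC)cc1OCOC | intermediate
6 | carbon tetrabromide | BrC(Br)(Br)Br | starting material
7 | methyl 3,3-dibromo-2-[4-methoxy-2,6-bis(methoxymethoxy)phenyl]acrylate | COC(=O)C(=C(Br)Br)c1c(OCOC)cc(OC)cc1OCOC | intermediate
8 | methyl 3,3-dibromo-2-(2,6-dihydroxy-4-methoxyphenyl)acrylate | COC(=O)C(=C(Br)Br)c1c(O)cc(OC)cc1O | intermediate
9 | 4-bromo-3-methoxyphenol | COc1cc(O)ccc1Br | starting material
10 | 1-bromo-2-methoxy-4-(methoxymethoxy)benzene | COCOc1ccc(Br)c(OC)c1 | intermediate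
11 | [2-methoxy-4-(methoxymethoxy)phenyl]lithium | [Li]c1ccc(OCOC)cc1OC | intermediate
12 | lithium [2-methoxy-4-(methoxymethoxy)phenyl]triisopropoxyborate | [Li+].COCOc1ccc([B-](OC(C)C)(OC(C)C)OC(C)C)c(OC)c1 | intermediate
13 | [2-methoxy-4-(methoxymethoxy)phenyl]boronic acid | COCOc1ccc(B(O)O)c(OC)c1 | intermediate
14 | methyl 2-bromo-4-hydroxy-6-methoxybenzofuran-3-carboxylate | COC(=O)c1c(Br)oc2cc(OC)cc(O)c12 | intermediate
15 | methyl 4-hydroxy-6-methoxy-2-[2-methoxy-4-(methoxymethoxy)phenyl]benzofuran-3-carboxylate | COCOc1ccc(-c2oc3cc(OC)cc(O)c3c2C(=O)OC)c(OC)c1 | intermediate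
16 | 2-methylbut-3-en-2-ol | C=CC(C)(C)O | starting material
17 | lithium 2-methylbut-3-en-2-olate | [Li+].[O-]C(C)(C)C=C | intermediate
18 | tert-butyl (2-methylbut-3-en-2-yl) carbonate | C=CC(C)(C)OC(=O)OC(C)(C)C | intermediate
19 | methyl 6-methoxy-2-[2-methoxy-4-(methoxymethoxy)phenyl]-4-[(2-methylbut-3-en-2-yl)oxy]benzofuran-3-carboxylate | COCOc1ccc(-c2oc3cc(OC)cc(OC(C)(C)C=C)c3c2C(=O)OC)c(OC)c1 | intermediate
20 | methyl 6-methoxy-2-[2-methoxy-4-(methoxymethoxy)phenyl]-5-(3-methylbut-2-en-1-yl)-4-oxo-4,5-dihydrobenzofuran-3-carboxylate (racemic, transient) | COCOc1ccc(-c2oc3C=C(OC)C(CC=C(C)C)C(=O)c3c2C(=O)OC)c(OC)c1 | intermediate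
21 | methyl 4-hydroxy-6-methoxy-2-[2-methoxy-4-(methoxymethoxy)phenyl]-5-(3-methylbut-2-en-1-yl)benzofuran-3-carboxylate | COCOc1ccc(-c2oc3cc(OC)c(CC=C(C)C)c(O)c3c2C(=O)OC)c(OC)c1 | intermediate
22 | 3-(hydroxymethyl)-6-methoxy-2-[2-methoxy-4-(methoxymethoxy)phenyl]-5-(3-methylbut-2-en-1-yl)benzofuran-4-ol | COCOc1ccc(-c2oc3cc(OC)c(CC=C(C)C)c(O)c3c2CO)c(OC)c1 | intermediate
23 | 4-hydroxy-6-methoxy-2-[2-methoxy-4-(methoxymethoxy)phenyl]-5-(3-methylbut-2-en-1-yl)benzofuran-3-carbaldehyde | COCOc1ccc(-c2oc3cc(OC)c(CC=C(C)C)c(O)c3c2C=O)c(OC)c1 | intermediate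
24 | ebenfuran IV, 4-hydroxy-2-(4-hydroxy-2-methoxyphenyl)-6-methoxy-5-(3-methylbut-2-en-1-yl)benzofuran-3-carbaldehyde | COc1cc(O)ccc1-c1oc2cc(OC)c(CC=C(C)C)c(O)c2c1C=O | target

**Step count**
Total step count: 13.
Longest linear sequence: 10 steps (steps 1, 2, 3, 4, 7, 9, 10, 11, 12, 13).

**The three steps most likely to fail**

Step 7.
- What may go wrong: the 5-endo closure may lag behind lactonisation of the phenoxide onto the ester. Hydrolytic loss of the C2 bromide or protodeboronation of the electron-rich boronic acid may also erode the coupling.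
- Fallback: it sets out from 5 (with 10 as the ring B partner) and comes back at 15. The furan is closed at the C2–H level and ring B is attached by C–H arylation instead of cross-coupling of a bromide.
- Wittig reaction of 5 with the ylide from (methoxymethyl)triphenylphosphonium chloride and KOtBu (THF, 0 °C) is a standard conversion of aryl glyoxylates. It should give methyl 3-methoxy-2-[4-methoxy-2,6-bis(methoxymethoxy)phenyl]acrylate F1 as an E/Z mixture.
- Methanolic HCl at reflux removes both MOM groups. One of the equivalent phenols adds to the protonated enol ether and methanol is lost, giving methyl 4-hydroxy-6-methoxybenzofuran-3-carboxylate F2.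
- Direct arylation of the acidic C2–H bond of F2 with bromide 10 by concerted metalation–deprotonation (Pd(OAc)2, PCy3·HBF4, pivalic acid, K2CO3, DMA, 110 °C) should then deliver 15.

Step 3.
- What may go wrong: the two ortho OMOM groups shield the ketone, so formation of the crowded oxaphosphetane may be slow. Attack of phosphine on the 1,2-dicarbonyl unit and loss of MOM groups may then take over.
- Fallback: it sets out from 5 and comes back at 7. The one-step olefination is replaced by addition of a small carbanion followed by dehydration.
- LiCHBr2 is generated from CH2Br2 and LiN(iPr)2 in THF at −90 °C in the presence of the non-enolisable keto ester. It should add to the ketone and, after a cold acid quench, give racemic methyl 3,3-dibromo-2-hydroxy-2-[4-methoxy-2,6-bis(methoxymethoxy)phenyl]propanoate F3.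
- SOCl2 in pyridine at 0 °C then dehydrates this tertiary benzylic alcohol. Its only β-hydrogen is the acidified CHBr2 hydrogen, so 7 is the only possible alkene.

Step 9.
- What may go wrong: the hydrogen-bonded, peri-hindered phenol may react sluggishly. Palladium may re-ionise the tertiary ether, so that it equilibrates towards the linear O-prenyl isomer, which would rearrange to the wrong C5 substituent.
- Fallback: it sets out from 15 and comes back at 19. It builds the tertiary ether without a π-allyl intermediate.
- O-alkylation with 3-chloro-3-methylbut-1-yne (K2CO3, KI, CuI cat., DMF, 60 °C) should give methyl 6-methoxy-2-[2-methoxy-4-(methoxymethoxy)phenyl]-4-[(2-methylbut-3-yn-2-yl)oxy]benzofuran-3-carboxylate F4.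
- Lindlar semihydrogenation of the terminal alkyne (H2, Pd/CaCO3 poisoned with Pb(OAc)2, quinoline, EtOAc, rt) then gives 19.

Further compounds
F1 | step 7 | methyl 3-methoxy-2-[4-methoxy-2,6-bis(methoxymethoxy)phenyl]acrylate (E/Z mixture) | COC=C(C(=O)OC)c1c(OCOC)cc(OC)cc1OCOC
F2 | step 7 | methyl 4-hydroxy-6-methoxybenzofuran-3-carboxylate | COC(=O)c1coc2cc(OC)cc(O)c12
F3 | step 3 | methyl 3,3-dibromo-2-hydroxy-2-[4-methoxy-2,6-bis(methoxymethoxy)phenyl]propanoate (racemic) | COC(=O)C(O)(C(Br)Br)c1c(OCOC)cc(OC)cc1OCOC
F4 | step 9 | methyl 6-methoxy-2-[2-methoxy-4-(methoxymethoxy)phenyl]-4-[(2-methylbut-3-yn-2-yl)oxy]benzofuran-3-carboxylate | COCOc1ccc(-c2oc3cc(OC)cc(OC(C)(C)C#C)c3c2C(=O)OC)c(OC)c1
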